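**Retrosynthetic overview**
1. The target is a mirror-symmetric trimer with no stereocentre: a central butanoylphloroglucinol ring A carries two identical 2-butanoylfilicinic acid rings B and B' through two CH2 bridges.
2. The last disconnections are the three aryl O–CH3 bonds of ring A and the two outer-ring C–C(=O)Pr bonds (O-to-C acyl transfer on the free triketones). Both are made in two directions at once.
3. Key disconnection: each ring B loses the ring carbons C(CH2Ar)=C(O) and shrinks to 3-ethoxy-4,4-dimethylcyclobut-2-enone. In the forward sense, the two ynol ether arms of one ring A core enlarge two such cyclobutenones from four to six members in a single thermal cascade.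
4. Enabling feature: in ring B the quaternary C(CH3)2 carbon lies between two oxygen-bearing ring carbons, and the three ring C–O carbons alternate (1,3,5). This maps onto one ketene C=O plus two alkoxyalkyne C–O carbons, and the C(CH3)2 terminus halts the benzannulation at the cyclohexadienone. The mirror plane of ring A (through C–butanoyl and the para C–O) makes both arms identical.
5. Ring order: ring A is bought as 1,3,5-trimethoxybenzene, the four-membered ring comes from a ketene/alkyne [2+2], and rings B and B' form together by ring expansion.

Key step: step 6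

Remark: every enolised β-triketone ring is drawn as the single enol tautomer used in the target SMILES; the tautomers interconvert freely and count as one compound.

**Step 1**
Reactants: 1 isobutyryl chloride; 2 ethoxyacetylene
Product: 4 3-ethoxy-4,4-dimethylcyclobut-2-en-1-one, via dimethylketene 3 (not isolated)
Conditions: Et3N, Et2O, 0 °C to reflux
Reagents that add atoms: none
Why: Et3N dehydrochlorinates 1 to dimethylketene 3, which undergoes the well-known regioselective ketene–alkoxyalkyne [2+2] cycloaddition (the CH terminus of 2 bonds to the ketene carbonyl carbon), so that OEt ends up next to the C(CH3)2 carbon.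

**Step 2**
Reactants: 5 1,3,5-trimethoxybenzene; 6 butanoic anhydride
Product: 7 1-(2,4,6-trimethoxyphenyl)butan-1-one
Conditions: Sc(OTf)3 (5 mol %), MeNO2, 50 °C
Reagents that add atoms: none
Why: Friedel–Crafts acylation of a strongly activated arene under catalytic Sc(OTf)3 is mild enough to spare the methyl ethers and is self-limiting because the first acyl group deactivates the ring.

**Step 3**
Reactants: 7 1-(2,4,6-trimethoxyphenyl)butan-1-one
Product: 8 1-[3,5-bis(bromomethyl)-2,4,6-trimethoxyphenyl]butan-1-one
Conditions: (CH2O)n, 33% HBr in AcOH, AcOH, rt to 40 °C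
Reagents that add atoms: paraformaldehyde, as formaldehyde (C=O); hydrogen bromide (Br)
Why: Twofold bromomethylation (Blanc-type electrophilic substitution) can occur only at the two remaining ring C–H positions, each activated by two ortho and one para methoxy group, and the ketone tempers the ring against diarylmethane formation.

**Step 4**
Reactants: 9 2-chloro-1,1-dimethoxyethane (chloroacetaldehyde dimethyl acetal)
Product: 11 tributyl(methoxyethynyl)stannane, via lithium methoxyacetylide 10 (not isolated)
Conditions: LiNEt2 (3 equiv), THF, 0 °C; then Bu3SnCl, −78 °C to rt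
Reagents that add atoms: tributyltin chloride (CCCC[Sn](Cl)(CCCC)CCCC)
Why: Base-induced loss of methanol and HCl from the chloroacetal followed by deprotonation is the standard entry to lithium alkoxyacetylides, and 10 is trapped at carbon by Bu3SnCl.

**Step 5**
Reactants: 8 1-[3,5-bis(bromomethyl)-2,4,6-trimethoxyphenyl]butan-1-one; 11 tributyl(methoxyethynyl)stannane (2.2 equiv)
Product: 12 1-[2,4,6-trimethoxy-3,5-bis(3-methoxyprop-2-yn-1-yl)phenyl]butan-1-one
Conditions: Pd2(dba)3 (2.5 mol %), P(2-furyl)3 (10 mol %), THF, 50 °C; chromatography on Et3N-deactivated silica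
Reagents that add atoms: none
Why: Twofold Stille coupling of a benzylic bromide with an alkynylstannane runs under neutral conditions, which the enolisable ketone and the acid-sensitive ynol ethers tolerate.

**Step 6**
Reactants: 12 1-[2,4,6-trimethoxy-3,5-bis(3-methoxyprop-2-yn-1-yl)phenyl]butan-1-one; 4 3-ethoxy-4,4-dimethylcyclobut-2-en-1-one (3 equiv)
Product: 16 1-{3,5-bis[(4-ethoxy-2-methoxy-5,5-dimethyl-6-oxocyclohexa-1,3-dien-1-yl)methyl]-2,4,6-trimethoxyphenyl}butan-1-one, via vinylketene 13 (not isolated), via bis(alkenylcyclobutenone) 14 (not isolated), via bis(dienylketene) 15 (not isolated)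
Conditions: toluene (about 1 M), sealed tube, 160 °C
Reagents that add atoms: none
Why: Proposed new method: heat opens 4 by conrotatory 4π cleavage of its C(=O)–C(CH3)2 bond to vinylketene 13, the ketene C=C of 13 adds [2+2] to each ynol ether arm of 12 to give 14, 14 opens in the same way to dienylketene 15, and 15 closes by disrotatory 6π electrocyclisation between the ketene carbon and the C(CH3)2 terminus, so that all four ring carbons of each molecule of 4 return in a ring enlarged by the two alkyne carbons (four to six members). The closest known reaction type is the Danheiser benzannulation of cyclobutenones with alkoxyalkynes together with the thermal ring expansion of 4-alkenylcyclobutenones; beyond it lie the 3-alkoxy-4,4-dimethyl substrate, the end of the cascade at a 6,6-dimethylcyclohexa-2,4-dienone that cannot tautomerise to a phenol, and the twofold run on one core. Ring closures: the transient four-membered rings of 14 form by [2+2] cycloaddition, and the two final six-membered rings form by 6π electrocyclisation, which is the thermally downhill direction of the dienylketene/cyclohexadienone pair. No stereocentre remains: the two CH centres of 14 form without control and are erased on ring opening, and because that opening is reversible the rotamer with the alkenyl group turned outward returns to 14 while only the inward one, drawn as 15, cyclises. The regioselectivity needed (ArCH2-bearing carbon next to C=O, ring oxygens 1,3,5) follows from the polarity of the ynol ether, whose carbon remote from oxygen attacks the ketene carbonyl carbon. Chemoselectivity rests on the substrate design: no O–H group is present to trap a ketene, methyl ynol ethers have no β-hydrogen for retro-ene loss of an alkene at this temperature, and high concentration with excess 4 favours capture of 13 over its dimerisation or 1,5-hydrogen shift.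

**Step 7**
Reactants: 16 bis(dialkoxycyclohexadienone) from step 6
Product: 17 1-{3,5-bis[(2,6-dihydroxy-3,3-dimethyl-4-oxocyclohexa-1,5-dien-1-yl)methyl]-2,4,6-trimethoxyphenyl}butan-1-one
Conditions: 2 M aq. HCl, THF, 60 °C, under N2
Reagents that add atoms: water (O)
Why: Acid hydrolysis of enol ethers and vinylogous esters (C-protonation, addition of water, loss of alcohol) frees both triketone rings, while the aryl methyl ethers, the aryl ketone and the CH2 bridges to the non-phenolic ring A are inert.

**Step 8**
Reactants: 17 bis(filicinic acid) from step 7; 18 butanoic acid (2.2 equiv)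
Product: 20 1-{3,5-bis[(5-butanoyl-2,6-dihydroxy-3,3-dimethyl-4-oxocyclohexa-1,5-dien-1-yl)methyl]-2,4,6-trimethoxyphenyl}butan-1-one, via bis(enol butanoate) 19 (not isolated)
Conditions: DCC (2.4 equiv), DMAP (0.5 equiv), CH2Cl2, 0 °C to rt
Reagents that add atoms: none
Why: Carbodiimide-mediated O-acylation of the acidic enols followed by DMAP-catalysed O-to-C acyl migration, the standard route to 2-acylcyclohexane-1,3-diones, ends at the only free ring carbon of each outer ring, where the chelated triketone is the thermodynamic sink.

**Step 9**
Reactants: 20 tri-O-methyl ether of the target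
Product: 21 CNP0086314.0 (filixic acid BBB)
Conditions: BBr3 (10 equiv), CH2Cl2, −78 °C to 0 °C; then H2O
Reagents that add atoms: none
Why: BBr3 cleavage of aryl methyl ethers is helped by chelation to the ketone for the two ortho ethers and by the twisted, more basic oxygen of the doubly flanked third ether, while the enolised triketones are merely held as boron chelates until work-up.

**Compound list**
1 | isobutyryl chloride | CC(C)C(=O)Cl | starting material
2 | ethoxyacetylene | C#COCC | starting material
3 | dimethylketene | CC(C)=C=O | intermediate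
4 | 3-ethoxy-4,4-dimethylcyclobut-2-en-1-one | CCOC1=CC(=O)C1(C)C | intermediate
5 | 1,3,5-trimethoxybenzene | COc1cc(OC)cc(OC)c1 | starting material
6 | butanoic anhydride | CCCC(=O)OC(=O)CCC | starting material
7 | 1-(2,4,6-trimethoxyphenyl)butan-1-one | CCCC(=O)c1c(OC)cc(OC)cc1OC | intermediate
8 | 1-[3,5-bis(bromomethyl)-2,4,6-trimethoxyphenyl]butan-1-one | CCCC(=O)c1c(OC)c(CBr)c(OC)c(CBr)c1OC | intermediate
9 | 2-chloro-1,1-dimethoxyethane | COC(CCl)OC | starting material
10 | lithium methoxyacetylide | [Li]C#COC | intermediate
11 | tributyl(methoxyethynyl)stannane | CCCC[Sn](CCCC)(CCCC)C#COC | intermediate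
12 | 1-[2,4,6-trimethoxy-3,5-bis(3-methoxyprop-2-yn-1-yl)phenyl]butan-1-one | CCCC(=O)c1c(OC)c(CC#COC)c(OC)c(CC#COC)c1OC | intermediate
13 | 3-ethoxy-4-methylpenta-1,3-dien-1-one, the (1-ethoxy-2-methylprop-1-enyl)ketene | CCOC(C=C=O)=C(C)C | intermediate
14 | 1-{3,5-bis[[3-(1-ethoxy-2-methylprop-1-en-1-yl)-2-methoxy-4-oxocyclobut-1-en-1-yl]methyl]-2,4,6-trimethoxyphenyl}butan-1-one (mixture of diastereomers at the two ring CH centres, both of which are lost later) | CCCC(=O)c1c(OC)c(CC2=C(OC)C(C(OCC)=C(C)C)C2=O)c(OC)c(CC2=C(OC)C(C(OCC)=C(C)C)C2=O)c1OC | intermediate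
15 | bis(dienylketene): ring A core of 12 whose two CH2 groups each carry C2 of a (3E)-5-ethoxy-3-methoxy-6-methylhepta-1,3,5-trien-1-one chain (ketene carbon chain and alkenyl group cis on C3=C4) | CCCC(=O)c1c(OC)c(CC(=C=O)/C(OC)=C\C(OCC)=C(C)C)c(OC)c(CC(=C=O)/C(OC)=C\C(OCC)=C(C)C)c1OC | intermediate
16 | 1-{3,5-bis[(4-ethoxy-2-methoxy-5,5-dimethyl-6-oxocyclohexa-1,3-dien-1-yl)methyl]-2,4,6-trimethoxyphenyl}butan-1-one | CCCC(=O)c1c(OC)c(CC2=C(OC)C=C(OCC)C(C)(C)C2=O)c(OC)c(CC2=C(OC)C=C(OCC)C(C)(C)C2=O)c1OC | intermediate
17 | 1-{3,5-bis[(2,6-dihydroxy-3,3-dimethyl-4-oxocyclohexa-1,5-dien-1-yl)methyl]-2,4,6-trimethoxyphenyl}butan-1-one | CCCC(=O)c1c(OC)c(CC2=C(O)C(C)(C)C(=O)C=C2O)c(OC)c(CC2=C(O)C(C)(C)C(=O)C=C2O)c1OC | intermediate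
18 | butanoic acid | CCCC(=O)O | starting material
19 | bis(enol butanoate) of 17 (one of several equilibrating O-acyl isomers) | CCCC(=O)c1c(OC)c(CC2=C(O)C(C)(C)C(=O)C=C2OC(=O)CCC)c(OC)c(CC2=C(O)C(C)(C)C(=O)C=C2OC(=O)CCC)c1OC | intermediate
20 | 1-{3,5-bis[(5-butanoyl-2,6-dihydroxy-3,3-dimethyl-4-oxocyclohexa-1,5-dien-1-yl)methyl]-2,4,6-trimethoxyphenyl}butan-1-one | CCCC(=O)c1c(OC)c(CC2=C(O)C(C)(C)C(=O)C(C(=O)CCC)=C2O)c(OC)c(CC2=C(O)C(C)(C)C(=O)C(C(=O)CCC)=C2O)c1OC | intermediate
21 | CNP0086314.0, 1-{3,5-bis[(5-butanoyl-2,6-dihydroxy-3,3-dimethyl-4-oxocyclohexa-1,5-dien-1-yl)methyl]-2,4,6-trihydroxyphenyl}butan-1-one | CCCC(=O)C1=C(O)C(Cc2c(O)c(CC3=C(O)C(C)(C)C(=O)C(C(=O)CCC)=C3O)c(O)c(C(=O)CCC)c2O)=C(O)C(C)(C)C1=O | target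

**Total step count:** 9.
**Longest linear sequence:** 7 (steps 2, 3, 5, 6, 7, 8, 9).

**Steps most likely to fail**

**Step 6.**
- What may go wrong: electrocyclic opening of the resonance-stabilised 3-alkoxycyclobutenone may be slow. The ketene would then appear only at temperatures where other processes outrun the double cycloaddition: its 1,5-hydrogen shift from the inward methyl group, its dimerisation, and polymerisation of the ynol ether arms. One arm may also lag behind the other.
- What is not critical: the mode of union. A direct [4+2] capture of the ketene would lead, after step 7, to the same triketone.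
- Fallback (known chemistry only): it sets out from 12 and comes back at 16.
- The same ketene 13 is made at or below room temperature by dehydrochlorination of an unsaturated acyl chloride.
- Commercial ethyl 4-methyl-3-oxopentanoate is treated with HC(OEt)3 and catalytic H2SO4 to give ethyl (E)-3-ethoxy-4-methylpent-2-enoate F1.
- LiOH saponifies it to (E)-3-ethoxy-4-methylpent-2-enoic acid F2, and (COCl)2 converts this to (E)-3-ethoxy-4-methylpent-2-enoyl chloride F3.
- Slow addition of F3 to 12 and Et3N in CH2Cl2 gives 13 by 1,4-elimination, and its [2+2] cycloaddition with both arms gives 14, which is now isolated.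
- Heating 14 in toluene at 110 °C brings about the known thermal ring expansion of 4-alkenylcyclobutenones, four to six members, to give 16.

**Step 5.**
- What may go wrong: protodestannylation or hydration of the ynol ether, homocoupling or solvolysis of the electron-rich benzylic bromide, and palladium-induced oligomerisation of the electron-rich alkyne.
- Fallback: it sets out from 5 and 11 and comes back at 12.
- The enolisable ketone was the reason for choosing a neutral cross-coupling. It is left out until the arms are in place, so that a plain SN2 alkylation can be used.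
- NBS brominates 5 to 2-bromo-1,3,5-trimethoxybenzene F4.
- Bromomethylation as in step 3 gives 1-bromo-3,5-bis(bromomethyl)-2,4,6-trimethoxybenzene F5.
- Tin–lithium exchange of 11 with n-BuLi gives amine-free 10. This displaces both benzylic bromides (THF/DMPU, −78 to 0 °C) to give 1-bromo-2,4,6-trimethoxy-3,5-bis(3-methoxyprop-2-yn-1-yl)benzene F6.
- Bromine–lithium exchange (n-BuLi, −78 °C) gives [2,4,6-trimethoxy-3,5-bis(3-methoxyprop-2-yn-1-yl)phenyl]lithium F7, which is acylated with N-methoxy-N-methylbutanamide to give 12.

**Step 9.**
- What may go wrong: incomplete cleavage of the hindered ether between the two bridges, and Lewis-acid-induced heterolysis of a bridge CH2–C bond once the phenols are freed, with loss or scrambling of the outer rings.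
- Fallback: it sets out from 17 and comes back at 21, with the order of the last two operations inverted.
- BBr3 is applied to 17. Its unacylated outer rings are weaker leaving groups and offer fewer Lewis-basic sites. The product is 1-{3,5-bis[(2,6-dihydroxy-3,3-dimethyl-4-oxocyclohexa-1,5-dien-1-yl)methyl]-2,4,6-trihydroxyphenyl}butan-1-one F8.
- The last step then runs under almost neutral conditions with 18, DCC and DMAP. The far more acidic outer-ring enols are acylated first to the bis(enol butanoate) of the free triphenol F9.
- DMAP then moves the acyl groups to the only free ring carbons of the molecule, which is the thermodynamic sink, to give 21.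
- Any aryl butanoate formed on the way is relayed by DMAP in the same manner or removed by brief methanolysis.

**Further compounds**
F1 | step 6 | ethyl (E)-3-ethoxy-4-methylpent-2-enoate | CCOC(=O)/C=C(/OCC)C(C)C
F2 | step 6 | (E)-3-ethoxy-4-methylpent-2-enoic acid | OC(=O)/C=C(/OCC)C(C)C
F3 | step 6 | (E)-3-ethoxy-4-methylpent-2-enoyl chloride | ClC(=O)/C=C(/OCC)C(C)C
F4 | step 5 | 2-bromo-1,3,5-trimethoxybenzene | COc1cc(OC)c(Br)c(OC)c1
F5 | step 5 | 1-bromo-3,5-bis(bromomethyl)-2,4,6-trimethoxybenzene | COc1c(Br)c(OC)c(CBr)c(OC)c1CBr
F6 | step 5 | 1-bromo-2,4,6-trimethoxy-3,5-bis(3-methoxyprop-2-yn-1-yl)benzene | COC#CCc1c(OC)c(Br)c(OC)c(CC#COC)c1OC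
F7 | step 5 | [2,4,6-trimethoxy-3,5-bis(3-methoxyprop-2-yn-1-yl)phenyl]lithium | [Li]c1c(OC)c(CC#COC)c(OC)c(CC#COC)c1OC
F8 | step 9 | 1-{3,5-bis[(2,6-dihydroxy-3,3-dimethyl-4-oxocyclohexa-1,5-dien-1-yl)methyl]-2,4,6-trihydroxyphenyl}butan-1-one | CCCC(=O)c1c(O)c(CC2=C(O)C(C)(C)C(=O)C=C2O)c(O)c(CC2=C(O)C(C)(C)C(=O)C=C2O)c1O
F9 | step 9 | bis(enol butanoate) of the free triphenol | CCCC(=O)c1c(O)c(CC2=C(O)C(C)(C)C(=O)C=C2OC(=O)CCC)c(O)c(CC2=C(O)C(C)(C)C(=O)C=C2OC(=O)CCC)c1O
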